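**Assumption:** the target SMILES (3'-hydroxy-5,6,7,2',4',5'-hexamethoxyflavone, C21H22O9) has no stereocentre, so it is achiral and no enantiocontrol is needed. The only stereo-element in the route is the (E)-alkene of the chalcone, and it is consumed in the last step.

## Retrosynthetic overview
1. The pyranone ring (ring C) is the only ring built. It is closed last, by forming O1–C2 and dehydrogenating a 2'-hydroxychalcone with I2/DMSO.
2. The chalcone Cα=Cβ bond is disconnected by Claisen–Schmidt condensation into an A-ring acetophenone and a B-ring benzaldehyde. The B-ring O-acetyl group is lost in the same operation, so no separate deprotection is needed.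
3. The A-ring ketone comes from ortho C-acetylation of 3,4,5-trimethoxyphenol.
4. The B-ring aldehyde comes from 1,2,4-trimethoxybenzene. The 3-OH is installed by ortho-lithiation, borylation and oxidation between two OMe groups. O-acetylation then switches off the para-directing power of that oxygen, and Vilsmeier formylation follows.
5. Both benzene rings are purchased, and the route is convergent (1 + 3 steps, then 2 steps).

## Route

**Step 1**
- Reactants: 1, 3,4,5-trimethoxyphenol
- Product: 2, 1-(6-hydroxy-2,3,4-trimethoxyphenyl)ethanone (2'-hydroxy-4',5',6'-trimethoxyacetophenone)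
- Conditions: AcOH, BF3·OEt2, 85 °C, 2–3 h; then ice-water
- Reagents that add atoms: acetic acid, CC(=O)O
- Why: This BF3-mediated Friedel–Crafts (Nencki/Fries-type) C-acylation can only occur at the two symmetry-equivalent positions ortho to OH, because para is blocked, and the BF2 chelate of the product prevents a second acylation.

**Step 2**
- Reactants: 3, 1,2,4-trimethoxybenzene
- Product: 4, 2,3,6-trimethoxyphenol
- Conditions: n-BuLi (1.1 equiv), THF, 0 °C → rt, 2 h; B(OMe)3, −78 °C → rt; then 30% H2O2, AcOH, 0 °C → rt
- Reagents that add atoms: hydrogen peroxide, OO (supplies the phenolic O; B(OMe)3 is transient and leaves no atoms)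
- Why: Directed ortho-metalation removes the C3–H flanked by two OMe groups, which is the cooperative 1,3-dimethoxy site, and borylation followed by oxidative 1,2-aryl migration turns the C–Li bond into C–OH.

**Step 3**
- Reactants: 4, 2,3,6-trimethoxyphenol
- Product: 5, 2,3,6-trimethoxyphenyl acetate
- Conditions: Ac2O, Et3N, DMAP (cat.), CH2Cl2, rt
- Reagents that add atoms: acetic anhydride, CC(=O)OC(C)=O
- Why: DMAP-catalysed O-acylation converts the strongly para-directing OH into a weakly donating OAc, so the three OMe groups control the next substitution.

**Step 4**
- Reactants: 5, 2,3,6-trimethoxyphenyl acetate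
- Product: 6, 3-acetoxy-2,4,5-trimethoxybenzaldehyde (3-formyl-2,5,6-trimethoxyphenyl acetate)
- Conditions: POCl3 (2.5 equiv), DMF, 0 → 70 °C; then aq NaOAc, rt
- Reagents that add atoms: DMF, CN(C)C=O (formyl carbon); water, O (carbonyl O, from iminium hydrolysis)
- Why: Vilsmeier–Haack formylation goes to the CH that is ortho and para to two OMe groups, the same preference that turns 1,2,4-trimethoxybenzene into asaraldehyde, whereas the other free CH has only one ortho OMe and a poorly donating para OAc.

**Step 5**
- Reactants: 2, 1-(6-hydroxy-2,3,4-trimethoxyphenyl)ethanone; 6, 3-acetoxy-2,4,5-trimethoxybenzaldehyde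
- Product: 7, (E)-1-(6-hydroxy-2,3,4-trimethoxyphenyl)-3-(3-hydroxy-2,4,5-trimethoxyphenyl)prop-2-en-1-one
- Conditions: KOH (10 equiv, 50% aq), EtOH, N2, rt, 48 h; then 2 M HCl, 0 °C, to pH 3–4 (any flavanone isomer is carried forward with 7)
- Reagents that add atoms: none (H2O and AcOH are lost)
- Why: In this Claisen–Schmidt aldol condensation with E1cB dehydration, which gives the thermodynamic (E)-enone, the acetate is saponified in situ to a phenoxide that is meta to the CHO and so does not deactivate it by resonance.

**Step 6**
- Reactants: 7, the (E)-chalcone
- Product: 8, Agecorynin G (3'-hydroxy-5,6,7,2',4',5'-hexamethoxyflavone)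
- Conditions: I2 (10 mol %), DMSO, 125 °C, 2–3 h; then aq Na2S2O3
- Reagents that add atoms: none (net loss of 2 H)
- Why: I2/DMSO oxidative cyclisation proceeds by 6-endo oxa-Michael closure to the flavanone, then α-iodination and HI elimination, with DMSO regenerating I2, and keeping iodine catalytic limits iodination of the free-phenol B ring and HI cleavage of the 5-OMe group.

## Compound list
| No. | Name | SMILES | Role |
|---|---|---|---|
| 1 | 3,4,5-trimethoxyphenol | COc1cc(O)cc(OC)c1OC | starting material |
| 2 | 1-(6-hydroxy-2,3,4-trimethoxyphenyl)ethanone | CC(=O)c1c(O)cc(OC)c(OC)c1OC | intermediate |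
| 3 | 1,2,4-trimethoxybenzene | COc1ccc(OC)c(OC)c1 | starting material |
| 4 | 2,3,6-trimethoxyphenol | COc1ccc(OC)c(OC)c1O | intermediate |
| 5 | 2,3,6-trimethoxyphenyl acetate | COc1ccc(OC)c(OC)c1OC(C)=O | intermediate |
| 6 | 3-acetoxy-2,4,5-trimethoxybenzaldehyde | COc1c(C=O)cc(OC)c(OC)c1OC(C)=O | intermediate |
| 7 | (E)-2',3-dihydroxy-2,4,4',5,5',6'-hexamethoxychalcone | COc1cc(O)c(C(=O)/C=C/c2cc(OC)c(OC)c(O)c2OC)c(OC)c1OC | intermediate |
| 8 | Agecorynin G (achiral) | COc1cc(-c2cc(=O)c3c(OC)c(OC)c(OC)cc3o2)c(OC)c(O)c1OC | target |

## Summary
- **Total steps:** 6. Compound 2 is also sold by catalogue suppliers, and buying it would remove Step 1.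
- **Longest linear sequence:** 5 steps (3 → 4 → 5 → 6 → 7 → 8).

## Steps most likely to fail, with fallbacks
1. **Step 4, regioselectivity and reactivity of the formylation.**
   - Risk: the para OMe is twisted out of plane by its two neighbours, so some of the isomer formylated para to OAc may form.
   - Fallback: install the carbon first and the last oxygen afterwards.
     - Acetylate 2,6-dimethoxyphenol and formylate it to 3-acetoxy-2,4-dimethoxybenzaldehyde.
     - Brominate at C5, which is para to the 2-OMe, ortho to the 4-OMe and meta to the CHO.
     - Carry out Cu(I)/NaOMe Ullmann-type methoxylation, which also removes the acetate, to give 3-hydroxy-2,4,5-trimethoxybenzaldehyde for Step 5.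
2. **Step 6, I2/DMSO on a very electron-rich free phenol.**
   - Risk: iodination at C6', oxidation of the B ring, or cleavage of the 5-OMe group.
   - Fallback: avoid any oxidative ring closure by using a Baker–Venkataraman route.
     - Exchange Ac for Bn on 6, then Pinnick-oxidise to the benzoic acid.
     - Esterify the acid with 2.
     - Effect base-induced acyl migration to the 1,3-diketone.
     - Cyclodehydrate with H2SO4/AcOH.
     - Remove the benzyl group with H2, Pd/C.
3. **Step 5, condensation of a deactivated, air-sensitive phenoxide aldehyde.**
   - Risk: slow conversion or oxidative degradation in strong base.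
   - Fallback: change the protecting-group strategy.
     - Convert 6 into the neutral 3-benzyloxy aldehyde (K2CO3/MeOH, then BnBr).
     - Carry the benzyl ether through the condensation and cyclisation.
     - Remove it by hydrogenolysis as a final step.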